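**Strategy.** Ring C of the lower flavan unit is cut across C3–C4 and O1–C8a. The step exploits that O1–C2–C3 is a latent ketone enolate (O–C=C) and that C4 and C8a are ortho neighbours on ring A: the lithium enolate of an α-(methoxymethoxy) aryl ketone is C-benzylated by a 2-bromobenzyl bromide and, in the same flask, palladium-catalysed enolate O-arylation closes ring C as a flav-2-ene ([3+3]). Unmasking gives a racemic flavan-3-one; hydrogenation under dynamic kinetic resolution sets C2 and C3. The benzylated epigallocatechin so obtained serves as both halves: C4 oxidation, 4β→8 condensation, double galloylation and hydrogenolysis complete rhodisin.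

Key step: step 5

Assumption: compounds 1, 5 and 6 are taken as catalogue chemicals; the electron-rich benzylic bromide 4 is assumed to survive long enough to be used crude directly after its preparation.

**Step 1**
Reactants: 1 1,3-bis(benzyloxy)-5-bromobenzene
Product: 2 2,4-bis(benzyloxy)-6-bromobenzaldehyde
Conditions: POCl3, DMF, 0 → 80 °C; then ice/H2O
Reagents that add atoms: N,N-dimethylformamide (CN(C)C=O), water (O)
Why: Vilsmeier–Haack formylation, in which the chloroiminium ion should attack the position para to one benzyloxy group and ortho to the other (next to bromine) rather than the more hindered position between the two benzyloxy groups, and hydrolysis of the iminium gives the aldehyde.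

**Step 2**
Reactants: 2 2,4-bis(benzyloxy)-6-bromobenzaldehyde
Product: 3 [2,4-bis(benzyloxy)-6-bromophenyl]methanol
Conditions: NaBH4, THF/MeOH, 0 °C
Reagents that add atoms: none
Why: Borohydride reduction of the aryl aldehyde to the benzylic alcohol leaves the aryl bromide and the benzyl ethers untouched.

**Step 3**
Reactants: 3 [2,4-bis(benzyloxy)-6-bromophenyl]methanol
Product: 4 1,5-bis(benzyloxy)-3-bromo-2-(bromomethyl)benzene
Conditions: PBr3, CH2Cl2, 0 °C; used crude at once
Reagents that add atoms: phosphorus tribromide (BrP(Br)Br)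
Why: The benzylic alcohol is converted through its phosphite ester into the bromide by SN2 displacement, and the electron-rich bromide is used immediately to avoid self-condensation.

**Step 4**
Reactants: 5 3,4,5-tris(benzyloxy)benzoyl chloride; 6 tributyl[(methoxymethoxy)methyl]stannane
Product: 7 2-(methoxymethoxy)-1-[3,4,5-tris(benzyloxy)phenyl]ethan-1-one
Conditions: PdCl2(PPh3)2 (5 mol %), toluene, 90 °C
Reagents that add atoms: none
Why: Migita–Kosugi–Stille acylation, in which the aroyl chloride adds oxidatively to zerovalent palladium, the α-alkoxymethyl group is transferred from tin in preference to butyl, and reductive elimination gives the α-alkoxy ketone.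

**Step 5**
Reactants: 7 2-(methoxymethoxy)-1-[3,4,5-tris(benzyloxy)phenyl]ethan-1-one; 4 1,5-bis(benzyloxy)-3-bromo-2-(bromomethyl)benzene
Product: 9 5,7-bis(benzyloxy)-3-(methoxymethoxy)-2-[3,4,5-tris(benzyloxy)phenyl]-4H-chromene, via C-benzylated ketone 8 (not isolated)
Conditions: LiN(SiMe3)2, THF, −78 °C; 4, −78 → 0 °C; then Pd2(dba)3 (3 mol %), DPEphos (7 mol %), NaOtBu, toluene, 90 °C
Reagents that add atoms: none
Why: LiN(SiMe3)2 turns 7 into its enolate, an O1–C2=C3 1,3-dinucleophile, which is C-benzylated at C3 by the benzylic bromide of 4 (SN2, new C3–C4 bond) to give 8; NaOtBu then regenerates the now tetrasubstituted enolate, zerovalent palladium inserts into the C8a–Br bond, the enolate oxygen O1 binds to palladium and C–O reductive elimination forms O1–C8a. The closest known reaction types are the domino C-benzylation/O-arylation of enolisable carbonyl compounds with 2-bromobenzyl bromides to 4H-chromenes and the palladium-catalysed intramolecular O-arylation of ketone enolates. Ring C is closed in a formal [3+3] annulation, the ring-closing event being reductive elimination from a seven-membered oxa-palladacycle to the six-membered enol ether; C-arylation at C3 would require a benzocyclobutene and should not compete. No stereocentre survives: the C3 centre of 8 is erased on enolisation, 9 is achiral, and C2 and C3 are set together in step 7. The step needs C- over O-benzylation (lithium enolate in THF, soft benzylic bromide, one equivalent at low temperature to avoid double alkylation), chemoselection between the two C–Br bonds (palladium is added only after the benzylic bromide is consumed) and the enolate geometry with O1 cis to C4, which should be reached because the enolate isomers equilibrate by proton exchange with tert-butanol at 90 °C while only the cyclisable isomer is drained.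

**Step 6**
Reactants: 9 5,7-bis(benzyloxy)-3-(methoxymethoxy)-2-[3,4,5-tris(benzyloxy)phenyl]-4H-chromene
Product: 10 5,7-bis(benzyloxy)-2-[3,4,5-tris(benzyloxy)phenyl]chroman-3-one (racemic at C2)
Conditions: Me3SiBr, CH2Cl2, −40 °C; then aq NaHCO3, MeOH
Reagents that add atoms: none
Why: Silyl-assisted acetal cleavage expels bromomethyl methyl ether and leaves the trimethylsilyl enol ether of the flavan-3-one, which is hydrolysed on the basic work-up with protonation at C2, so that protic acid and the ring-opening that would follow C3 protonation of the ene-diether are avoided and the benzyl ethers survive.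

**Step 7**
Reactants: 10 5,7-bis(benzyloxy)-2-[3,4,5-tris(benzyloxy)phenyl]chroman-3-one
Product: 11 (2R,3R)-5,7-bis(benzyloxy)-2-[3,4,5-tris(benzyloxy)phenyl]chroman-3-ol (penta-O-benzyl-(−)-epigallocatechin)
Conditions: H2 (20 atm), RuCl2[(S)-xylbinap][(S)-daipen] (1 mol %), KOtBu (10 mol %), i-PrOH/toluene, 25 °C
Reagents that add atoms: none
Why: Asymmetric ketone hydrogenation under dynamic kinetic resolution (Noyori type), in which KOtBu racemises the acidic C2–H (α-aryl, α-aryloxy) faster than reduction and the chiral ruthenium hydride should reduce the (2R)-ketone anti to the 2-aryl group to set C3 (R) and hence the 2,3-cis (2R,3R) alcohol, the sense being expected by analogy with 2-substituted cyclohexanones and the homogeneous catalyst sparing the benzyl ethers.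

**Step 8**
Reactants: 11 (2R,3R)-5,7-bis(benzyloxy)-2-[3,4,5-tris(benzyloxy)phenyl]chroman-3-ol
Product: 12 4β-(2-ethoxyethoxy) derivative of 11 (ether at C4 trans to the C3 hydroxyl; C2 and C3 as in 11)
Conditions: DDQ (2 equiv), 2-ethoxyethanol (5 equiv), CH2Cl2, rt
Reagents that add atoms: 2-ethoxyethanol (CCOCCO)
Why: Benzylic oxidation in which DDQ abstracts hydride from C4 (activated by ring A) and the quinone-methide-like cation is trapped by the alcohol trans to the C3 hydroxyl, a configuration that is erased again on ionisation in step 9.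

**Step 9**
Reactants: 12 4β-(2-ethoxyethoxy) derivative of 11; 11 (2R,3R)-5,7-bis(benzyloxy)-2-[3,4,5-tris(benzyloxy)phenyl]chroman-3-ol (4 equiv, excess recovered)
Product: 13 deca-O-benzyl epigallocatechin-(4β→8)-epigallocatechin (upper unit 2R,3R,4R; lower unit 2R,3R; both C3 hydroxyls free)
Conditions: Me3SiOTf (0.3 equiv), CH2Cl2, −78 → −40 °C; aq NaHCO3
Reagents that add atoms: none
Why: Friedel–Crafts-type proanthocyanidin condensation in which the Lewis acid ionises the C4 ether and C8 of ring A of 11 (the more nucleophilic position, used in excess to suppress oligomers) should attack the C4 cation from the β-face, anti to both the C3 hydroxyl and the 2-aryl group, setting upper C4 (R, 3,4-trans).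

**Step 10**
Reactants: 13 deca-O-benzyl epigallocatechin-(4β→8)-epigallocatechin; 5 3,4,5-tris(benzyloxy)benzoyl chloride (6 equiv)
Product: 14 hexadeca-O-benzyl rhodisin (3,3'-bis[3,4,5-tris(benzyloxy)benzoate] of 13)
Conditions: DMAP, pyridine, CH2Cl2, rt → 40 °C
Reagents that add atoms: none
Why: DMAP-catalysed acylation of both secondary C3 hydroxyls with excess acid chloride touches no stereocentre.

**Step 11**
Reactants: 14 hexadeca-O-benzyl rhodisin
Product: 15 rhodisin
Conditions: H2 (1 atm), Pd(OH)2/C, THF/MeOH/H2O, rt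
Reagents that add atoms: none
Why: Hydrogenolysis of all sixteen benzyl ethers under neutral conditions should leave the two gallate esters, the interflavan bond and the five stereocentres intact.

**Compound list**

1 | 1,3-bis(benzyloxy)-5-bromobenzene | Brc1cc(OCc2ccccc2)cc(OCc2ccccc2)c1 | starting material
2 | 2,4-bis(benzyloxy)-6-bromobenzaldehyde | O=Cc1c(Br)cc(OCc2ccccc2)cc1OCc1ccccc1 | intermediate
3 | [2,4-bis(benzyloxy)-6-bromophenyl]methanol | OCc1c(Br)cc(OCc2ccccc2)cc1OCc1ccccc1 | intermediate
4 | 1,5-bis(benzyloxy)-3-bromo-2-(bromomethyl)benzene | BrCc1c(Br)cc(OCc2ccccc2)cc1OCc1ccccc1 | intermediate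
5 | 3,4,5-tris(benzyloxy)benzoyl chloride | O=C(Cl)c1cc(OCc2ccccc2)c(OCc2ccccc2)c(OCc2ccccc2)c1 | starting material
6 | tributyl[(methoxymethoxy)methyl]stannane | CCCC[Sn](CCCC)(CCCC)COCOC | starting material
7 | 2-(methoxymethoxy)-1-[3,4,5-tris(benzyloxy)phenyl]ethan-1-one | COCOCC(=O)c1cc(OCc2ccccc2)c(OCc2ccccc2)c(OCc2ccccc2)c1 | intermediate
8 | 3-[2,4-bis(benzyloxy)-6-bromophenyl]-2-(methoxymethoxy)-1-[3,4,5-tris(benzyloxy)phenyl]propan-1-one (racemic) | COCOC(Cc1c(Br)cc(OCc2ccccc2)cc1OCc1ccccc1)C(=O)c1cc(OCc2ccccc2)c(OCc2ccccc2)c(OCc2ccccc2)c1 | intermediate (not isolated)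
9 | 5,7-bis(benzyloxy)-3-(methoxymethoxy)-2-[3,4,5-tris(benzyloxy)phenyl]-4H-chromene | COCOC1=C(c2cc(OCc3ccccc3)c(OCc3ccccc3)c(OCc3ccccc3)c2)Oc2cc(OCc3ccccc3)cc(OCc3ccccc3)c2C1 | intermediate
10 | 5,7-bis(benzyloxy)-2-[3,4,5-tris(benzyloxy)phenyl]chroman-3-one (racemic) | O=C1Cc2c(OCc3ccccc3)cc(OCc3ccccc3)cc2OC1c1cc(OCc2ccccc2)c(OCc2ccccc2)c(OCc2ccccc2)c1 | intermediate
11 | (2R,3R)-5,7-bis(benzyloxy)-2-[3,4,5-tris(benzyloxy)phenyl]chroman-3-ol | O[C@@H]1Cc2c(OCc3ccccc3)cc(OCc3ccccc3)cc2O[C@@H]1c1cc(OCc2ccccc2)c(OCc2ccccc2)c(OCc2ccccc2)c1 | intermediate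
12 | 4β-(2-ethoxyethoxy) derivative of 11 (C4 ether trans to C3–OH) | O[C@@H]1[C@@H](OCCOCC)c2c(OCc3ccccc3)cc(OCc3ccccc3)cc2O[C@@H]1c1cc(OCc2ccccc2)c(OCc2ccccc2)c(OCc2ccccc2)c1 | intermediate
13 | deca-O-benzyl epigallocatechin-(4β→8)-epigallocatechin | O[C@@H]1[C@@H](c2c(OCc3ccccc3)cc(OCc3ccccc3)c3c2O[C@H](c2cc(OCc4ccccc4)c(OCc4ccccc4)c(OCc4ccccc4)c2)[C@H](O)C3)c2c(OCc3ccccc3)cc(OCc3ccccc3)cc2O[C@@H]1c1cc(OCc2ccccc2)c(OCc2ccccc2)c(OCc2ccccc2)c1 | intermediate
14 | hexadeca-O-benzyl rhodisin | O=C(O[C@@H]1[C@@H](c2c(OCc3ccccc3)cc(OCc3ccccc3)c3c2O[C@H](c2cc(OCc4ccccc4)c(OCc4ccccc4)c(OCc4ccccc4)c2)[C@H](OC(=O)c2cc(OCc4ccccc4)c(OCc4ccccc4)c(OCc4ccccc4)c2)C3)c2c(OCc3ccccc3)cc(OCc3ccccc3)cc2O[C@@H]1c1cc(OCc2ccccc2)c(OCc2ccccc2)c(OCc2ccccc2)c1)c1cc(OCc2ccccc2)c(OCc2ccccc2)c(OCc2ccccc2)c1 | intermediate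
15 | rhodisin | O=C(O[C@@H]1[C@@H](c2c(O)cc(O)c3c2O[C@H](c2cc(O)c(O)c(O)c2)[C@H](OC(=O)c2cc(O)c(O)c(O)c2)C3)c2c(O)cc(O)cc2O[C@@H]1c1cc(O)c(O)c(O)c1)c1cc(O)c(O)c(O)c1 | target

**Step count and risks**

Total steps: 11. Longest linear sequence: 10 steps (steps 1, 2, 3, 5, 6, 7, 8, 9, 10, 11).

Steps most likely to fail:

Step 5 (key step). What may go wrong: O-benzylation of the chelated α-alkoxy enolate, or stalling of the C–O reductive elimination because chelation by the methoxymethoxy group holds the enolate oxygen away from C4, so that protodebromination takes over. Fallback, setting out from 4 and 5 and returning at 10: the C3 oxygen is left out of the annulation and introduced afterwards. Compound 5 is converted with MeMgBr and catalytic Fe(acac)3 (THF, −78 °C) into 1-[3,4,5-tris(benzyloxy)phenyl]ethan-1-one F1. Its lithium enolate (LiN(SiMe3)2, THF) is benzylated by 4 to 3-[2,4-bis(benzyloxy)-6-bromophenyl]-1-[3,4,5-tris(benzyloxy)phenyl]propan-1-one F2, which in the same flask (Pd2(dba)3, DPEphos, NaOtBu, toluene, 90 °C) should close by enolate O-arylation to 5,7-bis(benzyloxy)-2-[3,4,5-tris(benzyloxy)phenyl]-4H-chromene F3; here no chelating group is present and the enolate geometry with oxygen cis to the benzylic carbon is the favoured one. Epoxidation of the enol ether with dimethyldioxirane (acetone, −40 °C) gives the racemic 2,3-epoxyflavan F4, and MgBr2·OEt2 should promote opening at C2 and 1,2-hydride shift from C3 (Meinwald rearrangement) to the flavan-3-one 10.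

Step 7. What may go wrong: racemisation at C2 too slow relative to hydrogenation, or weak enantiofacial discrimination for a ketone flanked by two sp3 carbons, leading to eroded enantiomeric purity or to trans alcohol. Fallback, setting out from 10 and returning at 11: substrate-controlled reduction with LiBH(sec-Bu)3 (THF, −78 °C), hydride adding anti to the 2-aryl group, should give the racemic 2,3-cis alcohol, that is 11 together with its (2S,3S)-enantiomer F5; the two are separated by preparative chromatography on a cellulose tris(3,5-dimethylphenylcarbamate) phase.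

Step 9. What may go wrong: over-condensation to trimers and higher oligomers, and erosion of C8 versus C6 regioselectivity or of facial selectivity when the electrophile with a free C3 hydroxyl ionises. Fallback, setting out from 11 and 12 and returning at 14: esterification is moved ahead of the union. Acylation of 11 with 5 (DMAP, pyridine) gives octa-O-benzyl-epigallocatechin gallate F6, and acylation of 12 gives the 3-O-[3,4,5-tris(benzyloxy)benzoyl] ester of 12 F7. Me3SiOTf-mediated condensation of F7 with F6 should then proceed through a C3 acyloxonium ion (neighbouring-group participation) that shields the α-face and tempers the cation, giving 14 directly.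

**Further compounds**

F1 | step 5 | 1-[3,4,5-tris(benzyloxy)phenyl]ethan-1-one | CC(=O)c1cc(OCc2ccccc2)c(OCc2ccccc2)c(OCc2ccccc2)c1
F2 | step 5 | 3-[2,4-bis(benzyloxy)-6-bromophenyl]-1-[3,4,5-tris(benzyloxy)phenyl]propan-1-one | O=C(CCc1c(Br)cc(OCc2ccccc2)cc1OCc1ccccc1)c1cc(OCc2ccccc2)c(OCc2ccccc2)c(OCc2ccccc2)c1
F3 | step 5 | 5,7-bis(benzyloxy)-2-[3,4,5-tris(benzyloxy)phenyl]-4H-chromene | C1(c2cc(OCc3ccccc3)c(OCc3ccccc3)c(OCc3ccccc3)c2)=CCc2c(OCc3ccccc3)cc(OCc3ccccc3)cc2O1
F4 | step 5 | 5,7-bis(benzyloxy)-2,3-epoxy-2-[3,4,5-tris(benzyloxy)phenyl]chroman (racemic) | C12(c3cc(OCc4ccccc4)c(OCc4ccccc4)c(OCc4ccccc4)c3)OC1Cc1c(OCc3ccccc3)cc(OCc3ccccc3)cc1O2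
F5 | step 7 | (2S,3S)-5,7-bis(benzyloxy)-2-[3,4,5-tris(benzyloxy)phenyl]chroman-3-ol (enantiomer of 11) | O[C@H]1Cc2c(OCc3ccccc3)cc(OCc3ccccc3)cc2O[C@H]1c1cc(OCc2ccccc2)c(OCc2ccccc2)c(OCc2ccccc2)c1
F6 | step 9 | octa-O-benzyl-(−)-epigallocatechin gallate (3-O-[3,4,5-tris(benzyloxy)benzoyl] ester of 11) | O=C(O[C@@H]1Cc2c(OCc3ccccc3)cc(OCc3ccccc3)cc2O[C@@H]1c1cc(OCc2ccccc2)c(OCc2ccccc2)c(OCc2ccccc2)c1)c1cc(OCc2ccccc2)c(OCc2ccccc2)c(OCc2ccccc2)c1
F7 | step 9 | 3-O-[3,4,5-tris(benzyloxy)benzoyl] ester of 12 | O=C(O[C@@H]1[C@@H](OCCOCC)c2c(OCc3ccccc3)cc(OCc3ccccc3)cc2O[C@@H]1c1cc(OCc2ccccc2)c(OCc2ccccc2)c(OCc2ccccc2)c1)c1cc(OCc2ccccc2)c(OCc2ccccc2)c(OCc2ccccc2)c1
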